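**Retrosynthetic overview**
1. 20 ⇐ 19 ⇐ 16: Boc and TBS come off last; the (2E)-oct-2-enoate is put on O3 of N-Boc alcohol 16 with acid 17.
2. 16 ⇐ 15 ⇐ enol triflate 10 + octenyl silyl ether 13 (from epoxide 11): B-alkyl Suzuki coupling at C5, then hydrogenation from the convex face sets C5 and frees O3.
3. Key disconnection: ring B (C4a–C5–C6–C7–C8–C8a) of ketone 9 ⇐ cyclobutanone 8 + ethene; C5–C6 and C7–C8 are made together by inserting ethene into the C5–C8 bond.
4. Enabling feature: the strained four-membered ketone ring C4a–C5(=O)–C8–C8a, cis-fused to piperidine ring A in 8. Its acyl–methylene bond C5–C8 is activated by ring strain and by the C5 carbonyl that binds the catalyst, and the ring already holds C4a/C8a cis and C8 trans to the 2-methyl group.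
5. 8 ⇐ [2+2] of dichloroketene with enecarbamate 6 ⇐ cyclohydrocarbonylation of 3 ⇐ N-Boc-L-alaninal 1 + vinyl Grignard; ring order: A (piperidine), temporary cyclobutanone, B (carbocycle).

Key step: step 6

Remark: ring atoms carry the decahydroquinoline numbers of the target (N1, C2 … C8a) in every intermediate; 1, 11 and 17 are taken as commercial.

**Route**

Step 1
Reactants: 1 tert-butyl N-[(2S)-1-oxopropan-2-yl]carbamate (N-Boc-L-alaninal)
Product: 2 tert-butyl N-[(2S,3S)-3-hydroxypent-4-en-2-yl]carbamate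
Conditions: CH2=CHMgBr (2.5 equiv), THF, −78 to −20 °C; aq NH4Cl
Reagents that add atoms: vinylmagnesium bromide C=C[Mg]Br
Why: Grignard addition under Cram-chelate control (magnesium bridging the deprotonated carbamate nitrogen and the aldehyde oxygen) should favour the syn (2S,3S) amino alcohol, which sets C3 of the target; the anti epimer is to be removed by chromatography.

Step 2
Reactants: 2 tert-butyl N-[(2S,3S)-3-hydroxypent-4-en-2-yl]carbamate
Product: 3 tert-butyl N-[(2S,3S)-3-(benzyloxy)pent-4-en-2-yl]carbamate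
Conditions: BnOC(=NH)CCl3, TfOH (5 mol%), CH2Cl2/cyclohexane, 0 °C to rt
Reagents that add atoms: benzyl 2,2,2-trichloroacetimidate N=C(OCc1ccccc1)C(Cl)(Cl)Cl
Why: Acid-catalysed trichloroacetimidate O-benzylation avoids an alkoxide, so the carbamate cannot close to an oxazolidinone, and the benzyl ether is chosen because it leaves in the later hydrogenation.

Step 3
Reactants: 3 tert-butyl N-[(2S,3S)-3-(benzyloxy)pent-4-en-2-yl]carbamate
Product: 6 tert-butyl (2S,3S)-3-(benzyloxy)-2-methyl-3,4-dihydropyridine-1(2H)-carboxylate, via linear aldehyde 4 (not isolated), via cyclic hemiaminal 5 (not isolated)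
Conditions: Rh(acac)(CO)2 (1 mol%), BIPHEPHOS (2 mol%), CO/H2 (1:1, 4 bar), PPTS (5 mol%), toluene, 70 °C
Reagents that add atoms: carbon monoxide [C-]#[O+]
Why: Cyclohydrocarbonylation: linear-selective hydroformylation of the terminal alkene gives the aldehyde, the carbamate N–H closes the six-membered hemiaminal (6-exo-trig addition to C=O) and acid-catalysed loss of water gives the endocyclic enecarbamate with both stereocentres untouched.

Step 4
Reactants: 6 tert-butyl (2S,3S)-3-(benzyloxy)-2-methyl-3,4-dihydropyridine-1(2H)-carboxylate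
Product: 7 tert-butyl (1R,3S,4S,6S)-4-(benzyloxy)-8,8-dichloro-3-methyl-7-oxo-2-azabicyclo[4.2.0]octane-2-carboxylate
Conditions: Cl3CCOCl, Zn–Cu couple, Et2O/DME, 20 °C, ultrasound
Reagents that add atoms: trichloroacetyl chloride ClC(Cl)(Cl)C(Cl)=O
Why: Ketene–enecarbamate [2+2] cycloaddition in which the ketene carbonyl carbon bonds to the nucleophilic beta-carbon C4a and the CCl2 carbon to C8a, on the face opposite the 2-methyl and 3-benzyloxy groups, so that C4a and C8a are set cis to each other and C8 trans to the methyl group.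

Step 5
Reactants: 7 tert-butyl (1R,3S,4S,6S)-4-(benzyloxy)-8,8-dichloro-3-methyl-7-oxo-2-azabicyclo[4.2.0]octane-2-carboxylate
Product: 8 tert-butyl (1S,3S,4S,6S)-4-(benzyloxy)-3-methyl-7-oxo-2-azabicyclo[4.2.0]octane-2-carboxylate
Conditions: Zn dust, AcOH, rt
Reagents that add atoms: none
Why: Zinc-mediated reductive dechlorination of the alpha,alpha-dichloroketone should leave the strained ketone, the carbamate, the benzyl ether and all stereocentres untouched.

Step 6
Reactants: 8 tert-butyl (1S,3S,4S,6S)-4-(benzyloxy)-3-methyl-7-oxo-2-azabicyclo[4.2.0]octane-2-carboxylate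
Product: 9 tert-butyl (2S,3S,4aS,8aS)-3-(benzyloxy)-2-methyl-5-oxooctahydroquinoline-1(2H)-carboxylate
Conditions: [Rh(C2H4)2Cl]2 (5 mol%), IMes (1,3-dimesitylimidazol-2-ylidene, 10 mol%), 2-amino-3-picoline (30 mol%), TsOH·H2O (10 mol%), ethene (7 bar), THF, 120 °C; aq work-up
Reagents that add atoms: ethene C=C
Why: Proposed new method: condensation of the ketone with the 2-amino-3-picoline co-catalyst gives a transient ketimine whose pyridine nitrogen guides monovalent rhodium into the strained C5–C8 acyl–methylene bond of the four-membered ring, ethene then inserts into the Rh–C8 bond (C7–C8 formed) and C–C reductive elimination from the seven-membered rhodacycle forms C5–C6 before the ketimine is hydrolysed. The closest known reaction types are the rhodium/aminopyridine-catalysed intramolecular insertion of olefins into cyclobutanones (cut-and-sew carboacylation), the insertion of ethene gas into the C–C bond of 1-indanones by the same catalyst system and the nickel-catalysed intermolecular insertion of alkynes into cyclobutanones; the intermolecular union of ethene and a saturated cyclobutanone is the part that is not yet shown. Ring B is closed as a two-carbon ring expansion, a formal (4+2) union of the C5–C4a–C8a–C8 unit and ethene, so no exo or endo cyclisation mode applies. No new stereocentre arises: C4a and C8a are carried over from 8, and should C4a epimerise through the enamine the cis fusion is still preferred because a trans fusion would force C8 into A(1,3) strain against the N-Boc group. The step needs regioselective cleavage of C5–C8 and not C5–C4a, secured by the unsubstituted methylene (less hindered side, primary alkyl–rhodium), and it needs insertion to outrun loss of CO and beta-hydride elimination, for which the ethene pressure and the strongly donating carbene ligand are chosen.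

Step 7
Reactants: 9 tert-butyl (2S,3S,4aS,8aS)-3-(benzyloxy)-2-methyl-5-oxooctahydroquinoline-1(2H)-carboxylate
Product: 10 tert-butyl (2S,3S,4aS,8aS)-3-(benzyloxy)-2-methyl-5-{[(trifluoromethyl)sulfonyl]oxy}-3,4,4a,7,8,8a-hexahydroquinoline-1(2H)-carboxylate
Conditions: KHMDS, THF, −78 °C; PhNTf2, −78 to 0 °C
Reagents that add atoms: N-phenylbis(trifluoromethanesulfonimide) O=S(=O)(N(c1ccccc1)S(=O)(=O)C(F)(F)F)C(F)(F)F
Why: Kinetic deprotonation at the C6 methylene and not at the hindered ring-fusion C4a–H, followed by O-triflation of the enolate, should give the C5=C6 enol triflate without touching C4a.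

Step 8
Reactants: 11 (2R)-2-propyloxirane
Product: 12 (4R)-oct-7-en-4-ol
Conditions: allylMgBr, CuI (10 mol%), THF, −30 to 0 °C; aq NH4Cl
Reagents that add atoms: allylmagnesium bromide C=CC[Mg]Br
Why: Copper-catalysed SN2 opening of the terminal epoxide at its unsubstituted carbon leaves the (R) carbinol centre of the side chain intact.

Step 9
Reactants: 12 (4R)-oct-7-en-4-ol
Product: 13 tert-butyl(dimethyl){[(4R)-oct-7-en-4-yl]oxy}silane
Conditions: TBSCl, imidazole, DMF, rt
Reagents that add atoms: tert-butyldimethylsilyl chloride CC(C)(C)[Si](C)(C)Cl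
Why: Imidazole-promoted silylation protects the secondary alcohol as a silyl ether that survives borane, palladium, hydrogenation and carbodiimide but falls to acid at the end.

Step 10
Reactants: 10 tert-butyl (2S,3S,4aS,8aS)-3-(benzyloxy)-2-methyl-5-{[(trifluoromethyl)sulfonyl]oxy}-3,4,4a,7,8,8a-hexahydroquinoline-1(2H)-carboxylate; 13 tert-butyl(dimethyl){[(4R)-oct-7-en-4-yl]oxy}silane
Product: 15 tert-butyl (2S,3S,4aR,8aS)-3-(benzyloxy)-5-[(5R)-5-{[tert-butyl(dimethyl)silyl]oxy}octyl]-2-methyl-3,4,4a,7,8,8a-hexahydroquinoline-1(2H)-carboxylate, via B-alkyl borane 14 (not isolated)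
Conditions: 13, 9-BBN-H, THF, 0 °C to rt; then 10, Pd(dppf)Cl2 (5 mol%), AsPh3, aq K3PO4, DMF, 50 °C
Reagents that add atoms: none
Why: Anti-Markovnikov hydroboration of the terminal alkene and B-alkyl Suzuki–Miyaura coupling with the enol triflate should join the whole side chain to C5 without touching any stereocentre.

Step 11
Reactants: 15 tert-butyl (2S,3S,4aR,8aS)-3-(benzyloxy)-5-[(5R)-5-{[tert-butyl(dimethyl)silyl]oxy}octyl]-2-methyl-3,4,4a,7,8,8a-hexahydroquinoline-1(2H)-carboxylate
Product: 16 tert-butyl (2S,3S,4aR,5R,8aS)-5-[(5R)-5-{[tert-butyl(dimethyl)silyl]oxy}octyl]-3-hydroxy-2-methyloctahydroquinoline-1(2H)-carboxylate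
Conditions: H2 (3 bar), Pd(OH)2/C, EtOAc/EtOH, rt
Reagents that add atoms: none
Why: Heterogeneous hydrogenation should add hydrogen to C5=C6 from the convex face, anti to C4, which A(1,2) and A(1,3) strain hold pseudoaxial over the other face, so that H5 ends cis to H4a (5R), and the benzyl ether is hydrogenolysed in the same operation.

Step 12
Reactants: 16 tert-butyl (2S,3S,4aR,5R,8aS)-5-[(5R)-5-{[tert-butyl(dimethyl)silyl]oxy}octyl]-3-hydroxy-2-methyloctahydroquinoline-1(2H)-carboxylate; 17 (2E)-oct-2-enoic acid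
Product: 19 tert-butyl (2S,3S,4aR,5R,8aS)-5-[(5R)-5-{[tert-butyl(dimethyl)silyl]oxy}octyl]-2-methyl-3-{[(2E)-oct-2-enoyl]oxy}octahydroquinoline-1(2H)-carboxylate, via O-acylisourea 18 (not isolated)
Conditions: DCC, DMAP (cat.), CH2Cl2, 0 °C to rt
Reagents that add atoms: none
Why: Steglich esterification through the O-acylisourea and the acylpyridinium ion should acylate the only free hydroxyl with retention at C3, the nitrogen being masked as the carbamate.

Step 13
Reactants: 19 tert-butyl (2S,3S,4aR,5R,8aS)-5-[(5R)-5-{[tert-butyl(dimethyl)silyl]oxy}octyl]-2-methyl-3-{[(2E)-oct-2-enoyl]oxy}octahydroquinoline-1(2H)-carboxylate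
Product: 20 (2S,3S,4aR,5R,8aS)-5-[(5R)-5-hydroxyoctyl]-2-methyldecahydroquinolin-3-yl (2E)-oct-2-enoate
Conditions: TFA/CH2Cl2/H2O (10:10:1), 0 °C to rt; cold aq NaHCO3
Reagents that add atoms: none
Why: Acidolysis should remove the Boc group and the silyl ether in one operation, while the conjugated ester and all stereocentres are stable to acid and the brief cold neutralisation limits O-to-N acyl migration.

**Compound list**
1 | tert-butyl N-[(2S)-1-oxopropan-2-yl]carbamate (N-Boc-L-alaninal) | C[C@H](NC(=O)OC(C)(C)C)C=O | starting material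
2 | tert-butyl N-[(2S,3S)-3-hydroxypent-4-en-2-yl]carbamate | O[C@H]([C@H](C)NC(=O)OC(C)(C)C)C=C | intermediate
3 | tert-butyl N-[(2S,3S)-3-(benzyloxy)pent-4-en-2-yl]carbamate | c1ccccc1CO[C@H]([C@H](C)NC(=O)OC(C)(C)C)C=C | intermediate
4 | tert-butyl N-[(2S,3S)-3-(benzyloxy)-6-oxohexan-2-yl]carbamate | c1ccccc1CO[C@H]([C@H](C)NC(=O)OC(C)(C)C)CCC=O | intermediate
5 | tert-butyl (2S,3S)-3-(benzyloxy)-6-hydroxy-2-methylpiperidine-1-carboxylate (both C6 epimers) | c1ccccc1CO[C@H]2CCC(O)N(C(=O)OC(C)(C)C)[C@H]2C | intermediate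
6 | tert-butyl (2S,3S)-3-(benzyloxy)-2-methyl-3,4-dihydropyridine-1(2H)-carboxylate | c1ccccc1CO[C@H]2CC=CN(C(=O)OC(C)(C)C)[C@H]2C | intermediate
7 | tert-butyl (1R,3S,4S,6S)-4-(benzyloxy)-8,8-dichloro-3-methyl-7-oxo-2-azabicyclo[4.2.0]octane-2-carboxylate (cis-fused, four-membered ring anti to the methyl group) | c1ccccc1CO[C@H]2C[C@@H]3C(=O)C(Cl)(Cl)[C@@H]3N(C(=O)OC(C)(C)C)[C@H]2C | intermediate
8 | tert-butyl (1S,3S,4S,6S)-4-(benzyloxy)-3-methyl-7-oxo-2-azabicyclo[4.2.0]octane-2-carboxylate | c1ccccc1CO[C@H]2C[C@@H]3C(=O)C[C@@H]3N(C(=O)OC(C)(C)C)[C@H]2C | intermediate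
9 | tert-butyl (2S,3S,4aS,8aS)-3-(benzyloxy)-2-methyl-5-oxooctahydroquinoline-1(2H)-carboxylate (cis-fused) | c1ccccc1CO[C@H]2C[C@@H]3C(=O)CCC[C@@H]3N(C(=O)OC(C)(C)C)[C@H]2C | intermediate
10 | tert-butyl (2S,3S,4aS,8aS)-3-(benzyloxy)-2-methyl-5-{[(trifluoromethyl)sulfonyl]oxy}-3,4,4a,7,8,8a-hexahydroquinoline-1(2H)-carboxylate | c1ccccc1CO[C@H]2C[C@@H]3C(OS(=O)(=O)C(F)(F)F)=CCC[C@@H]3N(C(=O)OC(C)(C)C)[C@H]2C | intermediate
11 | (2R)-2-propyloxirane | CCC[C@@H]1CO1 | starting material
12 | (4R)-oct-7-en-4-ol | C=CCC[C@H](O)CCC | intermediate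
13 | tert-butyl(dimethyl){[(4R)-oct-7-en-4-yl]oxy}silane | C=CCC[C@H](O[Si](C)(C)C(C)(C)C)CCC | intermediate
14 | 9-[(5R)-5-{[tert-butyl(dimethyl)silyl]oxy}octyl]-9-borabicyclo[3.3.1]nonane | C(CCC[C@H](O[Si](C)(C)C(C)(C)C)CCC)B1C2CCCC1CCC2 | intermediate
15 | tert-butyl (2S,3S,4aR,8aS)-3-(benzyloxy)-5-[(5R)-5-{[tert-butyl(dimethyl)silyl]oxy}octyl]-2-methyl-3,4,4a,7,8,8a-hexahydroquinoline-1(2H)-carboxylate | c1ccccc1CO[C@H]2C[C@@H]3C(CCCC[C@H](O[Si](C)(C)C(C)(C)C)CCC)=CCC[C@@H]3N(C(=O)OC(C)(C)C)[C@H]2C | intermediate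
16 | tert-butyl (2S,3S,4aR,5R,8aS)-5-[(5R)-5-{[tert-butyl(dimethyl)silyl]oxy}octyl]-3-hydroxy-2-methyloctahydroquinoline-1(2H)-carboxylate | O[C@H]1C[C@@H]2[C@H](CCCC[C@H](O[Si](C)(C)C(C)(C)C)CCC)CCC[C@@H]2N(C(=O)OC(C)(C)C)[C@H]1C | intermediate
17 | (2E)-oct-2-enoic acid | CCCCC/C=C/C(=O)O | starting material
18 | O-[(2E)-oct-2-enoyl]-N,N'-dicyclohexylisourea | CCCCC/C=C/C(=O)OC(=NC1CCCCC1)NC1CCCCC1 | intermediate
19 | tert-butyl (2S,3S,4aR,5R,8aS)-5-[(5R)-5-{[tert-butyl(dimethyl)silyl]oxy}octyl]-2-methyl-3-{[(2E)-oct-2-enoyl]oxy}octahydroquinoline-1(2H)-carboxylate | CCCCC/C=C/C(=O)O[C@H]1C[C@@H]2[C@H](CCCC[C@H](O[Si](C)(C)C(C)(C)C)CCC)CCC[C@@H]2N(C(=O)OC(C)(C)C)[C@H]1C | intermediate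
20 | (2S,3S,4aR,5R,8aS)-5-[(5R)-5-hydroxyoctyl]-2-methyldecahydroquinolin-3-yl (2E)-oct-2-enoate | CCCCC/C=C/C(=O)O[C@H]1C[C@@H]2[C@H](CCCC[C@H](O)CCC)CCC[C@@H]2N[C@H]1C | target

**Step count and risks**
Total step count: 13. Longest linear sequence: 11 steps (steps 1–7 and 10–13); the side chain takes steps 8–9.

Steps most likely to fail:

1. Step 6 (Proposed new method). What may go wrong: loss of CO from the rhodacycle (ring contraction), beta-hydride or beta-nitrogen elimination before ethene inserts, competing insertion of rhodium into the C5–C4a bond, or thermal loss of the Boc group. The fallback uses known chemistry, sets out from enecarbamate 6 and comes back at ketone 9. [2+2] cycloaddition of 6 with vinylketene, generated from (2E)-but-2-enoyl chloride and Et3N, should give tert-butyl (1R,3S,4S,6S)-4-(benzyloxy)-8-ethenyl-3-methyl-7-oxo-2-azabicyclo[4.2.0]octane-2-carboxylate F1 with the regio- and facial sense of step 4. Photochemical 1,3-acyl shift of this beta,gamma-unsaturated ketone (hν 300 nm, benzene) moves C5 from C8 to the vinyl terminus and should give the ring-expanded tert-butyl (2S,3S,4aS,8aS)-3-(benzyloxy)-2-methyl-5-oxo-3,4,4a,5,6,8a-hexahydroquinoline-1(2H)-carboxylate F2. Hydrogenation of its C7=C8 bond with H2 and RhCl(PPh3)3, which leaves the benzyl ether alone, returns 9. In this fallback C7–C8 comes from the ketene and only C5–C6 is made in the ring expansion.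

2. Step 11. What may go wrong: migration of the C5=C6 double bond into the ring fusion on palladium before reduction, which would scramble C4a, or poor facial selectivity at C5. The fallback sets out from 15 and comes back at 16. Hydrogen-atom-transfer hydrogenation (Mn(dpm)3, PhSiH3, tert-butyl hydroperoxide, isopropanol) adds hydrogen to C6 and lets the tertiary C5 radical take its hydrogen from the open convex face. This should give the saturated benzyl ether tert-butyl (2S,3S,4aR,5R,8aS)-3-(benzyloxy)-5-[(5R)-5-{[tert-butyl(dimethyl)silyl]oxy}octyl]-2-methyloctahydroquinoline-1(2H)-carboxylate F3 as the more stable isomer with the side chain equatorial. Hydrogenolysis of the benzyl ether (H2, Pd(OH)2/C) then gives 16.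

3. Step 1. What may go wrong: poor syn/anti selectivity, because open (Felkin–Anh) transition states compete with the chelate. The fallback sets out from 1 and comes back at 2; it sets C3 by a catalyst-controlled ketone reduction instead of by C–C bond formation. Addition of lithium (trimethylsilyl)acetylide to 1 gives the epimeric alkynols tert-butyl N-[(2S,3RS)-3-hydroxy-5-(trimethylsilyl)pent-4-yn-2-yl]carbamate F4. Dess–Martin oxidation gives the ynone tert-butyl N-[(2S)-3-oxo-5-(trimethylsilyl)pent-4-yn-2-yl]carbamate F5. Asymmetric transfer hydrogenation with RuCl(p-cymene)[(R,R)-TsDPEN] in isopropanol should give the (3S)-alkynol tert-butyl N-[(2S,3S)-3-hydroxy-5-(trimethylsilyl)pent-4-yn-2-yl]carbamate F6. K2CO3 in methanol removes the silyl group to give tert-butyl N-[(2S,3S)-3-hydroxypent-4-yn-2-yl]carbamate F7, and semi-hydrogenation over Lindlar catalyst (Pd/CaCO3 poisoned with lead, quinoline) gives 2.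

**Further compounds**
F1 | step 6 | tert-butyl (1R,3S,4S,6S)-4-(benzyloxy)-8-ethenyl-3-methyl-7-oxo-2-azabicyclo[4.2.0]octane-2-carboxylate (C8 epimers) | c1ccccc1CO[C@H]2C[C@@H]3C(=O)C(C=C)[C@@H]3N(C(=O)OC(C)(C)C)[C@H]2C
F2 | step 6 | tert-butyl (2S,3S,4aS,8aS)-3-(benzyloxy)-2-methyl-5-oxo-3,4,4a,5,6,8a-hexahydroquinoline-1(2H)-carboxylate | c1ccccc1CO[C@H]2C[C@@H]3C(=O)CC=C[C@@H]3N(C(=O)OC(C)(C)C)[C@H]2C
F3 | step 11 | tert-butyl (2S,3S,4aR,5R,8aS)-3-(benzyloxy)-5-[(5R)-5-{[tert-butyl(dimethyl)silyl]oxy}octyl]-2-methyloctahydroquinoline-1(2H)-carboxylate | c1ccccc1CO[C@H]2C[C@@H]3[C@H](CCCC[C@H](O[Si](C)(C)C(C)(C)C)CCC)CCC[C@@H]3N(C(=O)OC(C)(C)C)[C@H]2C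
F4 | step 1 | tert-butyl N-[(2S,3RS)-3-hydroxy-5-(trimethylsilyl)pent-4-yn-2-yl]carbamate | C[Si](C)(C)C#CC(O)[C@H](C)NC(=O)OC(C)(C)C
F5 | step 1 | tert-butyl N-[(2S)-3-oxo-5-(trimethylsilyl)pent-4-yn-2-yl]carbamate | C[Si](C)(C)C#CC(=O)[C@H](C)NC(=O)OC(C)(C)C
F6 | step 1 | tert-butyl N-[(2S,3S)-3-hydroxy-5-(trimethylsilyl)pent-4-yn-2-yl]carbamate | O[C@H]([C@H](C)NC(=O)OC(C)(C)C)C#C[Si](C)(C)C
F7 | step 1 | tert-butyl N-[(2S,3S)-3-hydroxypent-4-yn-2-yl]carbamate | O[C@H]([C@H](C)NC(=O)OC(C)(C)C)C#C
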